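The route rests on enone ester 6. At this oxidation level the quaternary C6' of the cyclohexenone ring carries two CH2 arms (C5', C1'). C4'–C5'–C6'–C1' is therefore a prochiral 3,3-disubstituted cyclobutanol, and C3'=C2'–C7' is an allenyl group on its carbinol carbon. A Rh(I)/chiral bisphosphine catalyst cuts one of the two enantiotopic ring bonds of achiral allenylcyclobutanol 4 and closes the alkylrhodium onto the allenone. One operation turns the four-membered ring into the six-membered enone and sets the C7' methyl and the C6' stereocentre. C6' then controls C1' through a chelated alkynylation. The side-arm carbinol is bought as (R)-mevalonolactone, and both carboxyl groups come from one late double oxidation.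

Key step: step 3

Numbering (abscisic acid convention): C1' is the ring carbinol, C2' bears C7'H3, then C3', C4' (C=O) and C5'. C6' is quaternary and bears C9'H3 and C8'H2O. The side chain runs C1 (acid) to C5.
Assumption: 1, 10 and 15 are catalogue compounds. (R)-DTBM-SEGPHOS is written for step 3. Its sense of induction on this diastereomer must be confirmed in the first run, and the equally available (S)-ligand is used if the sense is opposite.

Step 1
Reactants: 1 methyl 1-methyl-3-oxocyclobutane-1-carboxylate
Product: 2 methyl 3-ethynyl-3-hydroxy-1-methylcyclobutane-1-carboxylate (OH cis to CO2Me; achiral)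
Conditions: HC≡CMgBr (1.1 equiv), THF, −78 → −20 °C; aq NH4Cl; chromatography to a single diastereomer
Reagents that add atoms: ethynylmagnesium bromide, C#C[Mg]Br
Why: In this Grignard 1,2-addition the strained cyclobutanone carbonyl is far more electrophilic than the tertiary ester, the acetylide should enter anti to the pseudo-axial ester so that OH ends cis to CO2Me, and since the product has a mirror plane through C1 and C3 only relative configuration is at stake.

Step 2
Reactants: 2 methyl 3-ethynyl-3-hydroxy-1-methylcyclobutane-1-carboxylate
Product: 4 methyl 3-hydroxy-1-methyl-3-(propa-1,2-dienyl)cyclobutane-1-carboxylate (OH cis to CO2Me; achiral), via propargylic amine 3 (not isolated)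
Conditions: (CH2O)n, CuI (0.5 equiv), Cy2NH, dioxane, reflux
Reagents that add atoms: paraformaldehyde (as formaldehyde), C=O
Why: In the Crabbé–Ma allenation, copper-mediated Mannich coupling of the terminal alkyne gives amine 3, whose 1,5-hydride shift and elimination deliver the terminal allene, a sequence that tolerates tertiary propargylic alcohols and esters and touches no ring centre.

Step 3
Reactants: 4 methyl 3-hydroxy-1-methyl-3-(propa-1,2-dienyl)cyclobutane-1-carboxylate
Product: 6 methyl (1S)-1,3-dimethyl-5-oxocyclohex-3-ene-1-carboxylate, via exo-methylene ketone 5 (not isolated)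
Conditions: [Rh(OH)(cod)]2 (2.5 mol %), (R)-DTBM-SEGPHOS (6 mol %), toluene, 80 °C; then DBU (10 mol %), rt
Reagents that add atoms: none
Why: Rh–OH deprotonates the tertiary alcohol of 4, and the chiral rhodium alkoxide undergoes strain-driven β-carbon elimination of one of the two enantiotopic C(carbinol)–CH2 ring bonds, which unmasks C4' as an allenyl ketone and leaves a neopentyl σ-alkylrhodium at C1'. This alkylrhodium adds 1,4 to the central allene carbon C2' (6-endo-dig closure of the only new ring, forming C1'–C2'), and the rhodium dienolate is protonated by the next molecule of 4 to give 5, which DBU conjugates to 6. The closest known reaction type is the Rh(I)-catalysed enantioselective ring expansion of allenyl tert-cyclobutanols to 5,5-disubstituted 3-methylcyclohex-2-enones. The single new stereocentre C6' is not a reacting atom: it becomes stereogenic because its two CH2 arms are differentiated, and the bisphosphine chooses the arm in the β-carbon elimination, acting on one diastereomer of 4 so that it reads one defined carbinol environment. The step needs β-carbon elimination to beat a 1,2-shift to a cyclopentanone, and ring closure to beat protodemetalation or β-hydride loss; the Rh–O bond, the absence of β-hydrogens at quaternary C6' and the tethered electrophilic allenone secure this, with the ester as a spectator.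

Step 4
Reactants: 6 methyl (1S)-1,3-dimethyl-5-oxocyclohex-3-ene-1-carboxylate
Product: 8 methyl (1R)-1,3-dimethyl-2,5-dioxocyclohex-3-ene-1-carboxylate, via allylic tert-butyl peroxide 7 (not isolated)
Conditions: Rh2(cap)4 (1 mol %), t-BuOOH (70 % aq), 1,2-dichloroethane, 40 °C, no base
Reagents that add atoms: tert-butyl hydroperoxide, CC(C)(C)OO
Why: In this dirhodium caprolactamate/TBHP allylic oxidation of an α,β-enone to the 1,4-enedione, the tert-butylperoxyl radical should abstract hydrogen from the secondary γ-position C1'H2 rather than the primary C7'H3, mixed peroxide 7 collapses to the ketone, base is omitted because 8 is a hydrolysis-sensitive β-keto ester, and quaternary C6' cannot epimerise (its descriptor changes only through CIP priorities).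

Step 5
Reactants: 8 methyl (1R)-1,3-dimethyl-2,5-dioxocyclohex-3-ene-1-carboxylate
Product: 9 methyl (7R)-7,9-dimethyl-8-oxo-1,4-dioxaspiro[4.5]dec-9-ene-7-carboxylate (C4' ethylene ketal)
Conditions: TMSOCH2CH2OTMS, TMSOTf (5 mol %), CH2Cl2, −78 → −20 °C
Reagents that add atoms: 1,2-bis(trimethylsilyloxy)ethane, C[Si](C)(C)OCCO[Si](C)(C)C
Why: Noyori ketalisation under non-aqueous kinetic conditions should take only the C4' carbonyl, flanked by CH and CH2, because the C1' carbonyl is shielded by quaternary C6' and methyl-bearing C2', the selectivity familiar from 4-oxoisophorone.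

Step 6
Reactants: 10 (2Z)-3-methylpent-2-en-4-yn-1-ol
Product: 11 triethyl[(2Z)-3-methylpent-2-en-4-ynyloxy]silane
Conditions: TESCl, imidazole, CH2Cl2, 0 °C
Reagents that add atoms: chlorotriethylsilane, CC[Si](Cl)(CC)CC
Why: This is routine silylation of a primary allylic alcohol, with TES chosen because it survives acetylide formation and hydride reduction yet can later be oxidised directly.

Step 7
Reactants: 11 triethyl[(2Z)-3-methylpent-2-en-4-ynyloxy]silane; 9 C4'-ketal keto ester
Product: 13 (1'S,6'R)-propargylic alcohol (9 with OH at C1' cis to C9'H3 plus the (3Z)-3-methyl-5-(triethylsilyloxy)pent-3-en-1-ynyl chain cis to CO2Me), via alkynylmagnesium bromide 12 (not isolated)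
Conditions: 11, EtMgBr, THF, 40 °C; dilute with toluene; 9, −20 °C → rt; aq NH4Cl
Reagents that add atoms: none
Why: In this chelation-controlled (Cram-chelate) 1,2-addition of an alkynyl Grignard reagent to a non-enolisable β-keto ester, Mg(II) ties C1'=O to the ester carbonyl and so places CO2Me pseudo-equatorial and C9'H3 pseudo-axial, which makes the slim acetylide enter anti to that methyl and sets C1' with the chain cis to C8' and OH cis to C9'.

Step 8
Reactants: 13 (1'S,6'R)-propargylic alcohol
Product: 14 (1'R,6'S)-diol (C4' ethylene ketal; C8'H2OH; C1'-OH; (1E,3Z)-3-methyl-5-(triethylsilyloxy)penta-1,3-dienyl chain)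
Conditions: Red-Al (5 equiv), THF, 0 °C → rt; Rochelle salt
Reagents that add atoms: none
Why: Alkoxide-directed trans-hydroalumination of the propargylic alcohol by Red-Al gives the (E)-alkene after protonolysis, while the same reagent reduces the ester to C8'H2OH; the ketal, the TES ether and the (Z)-alkene are inert, and neither stereocentre changes spatially.

Step 9
Reactants: 15 (R)-mevalonolactone
Product: 18 (3R)-3-hydroxy-3-methyl-5-(triethylsilyloxy)pentanoic acid, via potassium mevalonate 16 (not isolated), via bis-silyl derivative 17 (not isolated)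
Conditions: KOH (1.0 equiv), MeOH–H2O, rt, evaporate; TESCl (2.1 equiv), imidazole, DMF, 0 °C; pH 5 buffer work-up
Reagents that add atoms: potassium hydroxide, [K+].[OH-]; chlorotriethylsilane, CC[Si](Cl)(CC)CC
Why: Lactone saponification, silylation of the carboxylate and primary alcohol, and hydrolysis of the labile silyl ester on work-up differentiate the two arms of the purchased (3R) carbinol by oxidation level without touching it, the tertiary alcohol being too hindered for TESCl/imidazole and 18 being used at once.

Step 10
Reactants: 14 (1'R,6'S)-diol; 18 (3R)-3-hydroxy-3-methyl-5-(triethylsilyloxy)pentanoic acid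
Product: 19 C8' ester of 14 with 18 (bis-TES ether; C4' ketal)
Conditions: EDC·HCl, DMAP, CH2Cl2, 0 °C → rt
Reagents that add atoms: none
Why: In this Steglich esterification only the primary C8'-OH is acylated because both tertiary alcohols are inert, and with C4' still ketalised the free C8'-OH of 14 has no enone to add to.

Step 11
Reactants: 19 bis-TES ester
Product: 20 dialdehyde ((2Z,4E)-dienal plus 3-hydroxy-3-methyl-5-oxopentanoate; C4' ketal)
Conditions: (COCl)2, DMSO, CH2Cl2, −78 → −40 °C; Et3N, −78 → 0 °C
Reagents that add atoms: none
Why: In this Swern oxidation applied directly to primary triethylsilyl ethers, the chlorosulfonium salt displaces silicon from both unhindered CH2OTES groups and base then gives both aldehydes, so a free δ-hydroxy ester that could lactonise and expel C8'-OH never appears, while the hindered tertiary alcohols and the ketal stay untouched at low temperature.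

Step 12
Reactants: 20 dialdehyde
Product: 21 diacid C4' ketal
Conditions: NaClO2, NaH2PO4, 2-methyl-2-butene, t-BuOH–H2O, 0 °C → rt
Reagents that add atoms: sodium chlorite, [Na+].[O-]Cl=O
Why: Pinnick oxidation converts both aldehydes to acids near pH 4 without Z/E isomerisation or retro-aldol cleavage, and 2-methyl-2-butene keeps HOCl away from the diene.

Step 13
Reactants: 21 diacid C4' ketal
Product: 22 target CNP0183058.1
Conditions: 1 M HCl, THF, 0 °C → rt
Reagents that add atoms: water, O
Why: Acid hydrolysis of the allylic ketal is fast and unmasks the C4' enone, the C8' ester blocks oxa-Michael closure onto C2', and the emerging carbonyl destabilises a C1' cation so the tertiary alcohols and all stereocentres persist.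

Compound list
1 | methyl 1-methyl-3-oxocyclobutane-1-carboxylate | COC(=O)C1(C)CC(=O)C1 | starting material
2 | methyl 3-ethynyl-3-hydroxy-1-methylcyclobutane-1-carboxylate, OH cis to CO2Me | COC(=O)[C@]1(C)C[C@@](O)(C#C)C1 | intermediate
3 | methyl 3-[3-(dicyclohexylamino)prop-1-ynyl]-3-hydroxy-1-methylcyclobutane-1-carboxylate, OH cis to CO2Me | COC(=O)[C@]1(C)C[C@@](O)(C#CCN(C2CCCCC2)C2CCCCC2)C1 | intermediate
4 | methyl 3-hydroxy-1-methyl-3-(propa-1,2-dienyl)cyclobutane-1-carboxylate, OH cis to CO2Me | COC(=O)[C@]1(C)C[C@@](O)(C=C=C)C1 | intermediate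
5 | methyl (1S)-1-methyl-3-methylidene-5-oxocyclohexane-1-carboxylate | C=C1CC(=O)C[C@@](C)(C(=O)OC)C1 | intermediate
6 | methyl (1S)-1,3-dimethyl-5-oxocyclohex-3-ene-1-carboxylate | CC1=CC(=O)C[C@@](C)(C(=O)OC)C1 | intermediate
7 | methyl (1R)-2-(tert-butylperoxy)-1,3-dimethyl-5-oxocyclohex-3-ene-1-carboxylate (C2 epimers) | CC1=CC(=O)C[C@@](C)(C(=O)OC)C1OOC(C)(C)C | intermediate
8 | methyl (1R)-1,3-dimethyl-2,5-dioxocyclohex-3-ene-1-carboxylate | CC1=CC(=O)C[C@@](C)(C(=O)OC)C1=O | intermediate
9 | methyl (7R)-7,9-dimethyl-8-oxo-1,4-dioxaspiro[4.5]dec-9-ene-7-carboxylate | CC1=CC2(OCCO2)C[C@@](C)(C(=O)OC)C1=O | intermediate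
10 | (2Z)-3-methylpent-2-en-4-yn-1-ol | C#C/C(C)=C\CO | starting material
11 | triethyl[(2Z)-3-methylpent-2-en-4-ynyloxy]silane | C#C/C(C)=C\CO[Si](CC)(CC)CC | intermediate
12 | alkynylmagnesium bromide of 11 | Br[Mg]C#C/C(C)=C\CO[Si](CC)(CC)CC | intermediate
13 | (1'S,6'R)-propargylic alcohol, chain cis to CO2Me, OH cis to C9'H3, C4' ketal | CC1=CC2(OCCO2)C[C@@](C)(C(=O)OC)[C@@]1(O)C#C/C(C)=C\CO[Si](CC)(CC)CC | intermediate
14 | (1'R,6'S)-diol with (1E,3Z)-dienyl chain, terminal OTES, C4' ketal | CC1=CC2(OCCO2)C[C@@](C)(CO)[C@@]1(O)/C=C/C(C)=C\CO[Si](CC)(CC)CC | intermediate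
15 | (R)-mevalonolactone | C[C@@]1(O)CCOC(=O)C1 | starting material
16 | potassium (R)-mevalonate | [K+].[O-]C(=O)C[C@](C)(O)CCO | intermediate
17 | triethylsilyl (3R)-3-hydroxy-3-methyl-5-(triethylsilyloxy)pentanoate | CC[Si](CC)(CC)OC(=O)C[C@](C)(O)CCO[Si](CC)(CC)CC | intermediate
18 | (3R)-3-hydroxy-3-methyl-5-(triethylsilyloxy)pentanoic acid | OC(=O)C[C@](C)(O)CCO[Si](CC)(CC)CC | intermediate
19 | C8' (3R)-mevalonate ester of 14, bis-TES ether, C4' ketal | CC1=CC2(OCCO2)C[C@@](C)(COC(=O)C[C@](C)(O)CCO[Si](CC)(CC)CC)[C@@]1(O)/C=C/C(C)=C\CO[Si](CC)(CC)CC | intermediate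
20 | dialdehyde, C4' ketal | CC1=CC2(OCCO2)C[C@@](C)(COC(=O)C[C@](C)(O)CC=O)[C@@]1(O)/C=C/C(C)=C\C=O | intermediate
21 | diacid, C4' ketal | CC1=CC2(OCCO2)C[C@@](C)(COC(=O)C[C@](C)(O)CC(=O)O)[C@@]1(O)/C=C/C(C)=C\C(=O)O | intermediate
22 | CNP0183058.1 | CC1=CC(=O)C[C@@](C)(COC(=O)C[C@](C)(O)CC(=O)O)[C@@]1(O)/C=C/C(C)=C\C(=O)O | target

Total step count: 13. Longest linear sequence: 11 steps (1–5, 7, 8, 10–13). Steps 6 and 9 prepare the two side fragments.

Steps most likely to fail

Step 3. The catalyst may discriminate poorly between the two enantiotopic ring bonds, for instance because the cis ester competes for a coordination site on the rhodium alkoxide. The fallback sets out from 4 and returns at 6. The same four-to-six ring expansion is run with an achiral catalyst ([Rh(OH)(cod)]2/dppb) to give racemic enone ester F1. LiOH saponification gives racemic acid F2. Crystallisation of its salt with one enantiomer of 1-phenylethylamine (chosen by trial), then acidification, gives (1S)-acid F3. MeI/K2CO3 in DMF returns 6. Absolute configuration then rests on a classical resolution instead of catalysis.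

Step 7. Facial selectivity may be poor if the non-chelated conformer with an axial ester reacts. The β-alkoxide ester may also open by retro-aldol cleavage on warming. The fallback sets out from 9 and returns at 14. LiAlH4 reduces ketone and ester to (6'S)-diol F4. MnO2 re-oxidises only the allylic C1' alcohol to (6'S)-β-hydroxy enone F5. Excess 12 first forms the C8' magnesium alkoxide. This covalent six-membered chelate with C1'=O, together with the now larger equatorial CH2O group, leaves C9'H3 axial and directs the acetylide to the same face, giving (1'S,6'S)-propargylic diol F6. Red-Al then reduces only the alkyne and delivers 14.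

Step 4. Hydrogen abstraction at the neopentyl C1'H2 may be slow. Competing oxidation at C7'H3 or over-oxidation of the sensitive enedione may then take over. The fallback sets out from 6 and returns at 8. TBSOTf/Et3N gives the extended silyl dienol ether F7. Peracid oxidation (m-CPBA, NaHCO3; vinylogous Rubottom oxidation) places oxygen at the γ-carbon C1' to give γ-hydroxy enone F8. Dess–Martin periodinane oxidises F8 to 8. The radical C–H oxidation is thus replaced by an ionic, regiodefined oxygenation.

Further compounds
F1 | step 3 | racemic methyl 1,3-dimethyl-5-oxocyclohex-3-ene-1-carboxylate | CC1=CC(=O)CC(C)(C(=O)OC)C1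
F2 | step 3 | racemic 1,3-dimethyl-5-oxocyclohex-3-ene-1-carboxylic acid | CC1=CC(=O)CC(C)(C(=O)O)C1
F3 | step 3 | (1S)-1,3-dimethyl-5-oxocyclohex-3-ene-1-carboxylic acid | CC1=CC(=O)C[C@@](C)(C(=O)O)C1
F4 | step 7 | (6'S)-diol, C4' ketal, C1' epimers | CC1=CC2(OCCO2)C[C@@](C)(CO)C1O
F5 | step 7 | (6'S)-β-hydroxy enone, C4' ketal | CC1=CC2(OCCO2)C[C@@](C)(CO)C1=O
F6 | step 7 | (1'S,6'S)-propargylic diol, C4' ketal | CC1=CC2(OCCO2)C[C@@](C)(CO)[C@@]1(O)C#C/C(C)=C\CO[Si](CC)(CC)CC
F7 | step 4 | extended tert-butyldimethylsilyl dienol ether of 6 | CC=1C=C(O[Si](C)(C)C(C)(C)C)C[C@@](C)(C(=O)OC)C=1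
F8 | step 4 | γ-hydroxy enone, C1' epimers | CC1=CC(=O)C[C@@](C)(C(=O)OC)C1O
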